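If the enzyme cycle ran with nothing beside it, each target would cost one starting material and one second substrate. With [second substrate] = 0.0350 M below [starting material] = 0.050 M, the second substrate would be the limiting reagent, and target would end at 70.0 % of the starting material charged.

all flasks: starting material 0.050 M; free enzyme 1.8 µM; temperature 5 °C
- Wednesday's: second substrate 0.035 M; the very flask that is asked about, followed so far
- flask: second substrate 0.0350 M; time 10 h

Wednesday's run (percent of the starting material charged)

| time / h | target / % | starting material / % |
|---|---|---|
| 0.667 | 13 | 77 |
| 1.00 | 14 | 69 |
| 1.33 | 17 | 64 |
| 2.50 | 26 | 48 |
| 3.00 | 28 | 49 |
| 5.00 | 31 | 35 |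
| 8.00 | 31 | 33 |

(standard deviation of a reading: 1.5 percentage points)

1. target, in percent of the starting material first charged, at 10 h
2. the option that brings most further target ("none" if no option brings more than 2 percentage points) (east / north-east / north / west / south-east / none)
3. target present, with what was taken out counted in, in percent of the starting material first charged, after east
4. target present, with what was taken out counted in, in percent of the starting material first charged, after south-east

- east: at 10 h add second substrate, 100 % of the amount charged, then wait 10 h
- north-east: at 10 h raise the temperature by 25 K, then wait 10 h
- north: change nothing and wait 10 h more
- west: at 10 h take out 90 % of the target then present, then wait 10 h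
- south-east: at 10 h add free enzyme, 100 % of the amount charged, then wait 10 h

- target taken out counts as made
- the numbers in the tables scatter with a standard deviation of 1.5 percentage points
- on the list of suspects stand: free enzyme -> unfolded enzyme; starting material + free enzyme <-> first complex; first complex -> loaded enzyme + first product; second substrate + loaded enzyme <-> second complex; second complex -> free enzyme + target; starting material + first product -> side product; 2 second substrate -> homo dimer
- the earlier runs do not show what temperature does; that part of a forecast is a guess
- additions bring no volume worth counting

Now I add the scavenging step, starting material + first product to side product. I read its weight from the last two readings of Wednesday's run, replacing the curve by their mean, 0.470, and I call this y, the yield per starting material: target made per starting material consumed. The mean carries an error, since the first reading gives 0.565, so y may read low. With y, consuming the whole charge of starting material gives 47.0 % of target, less than the bare cycle's figure.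

Then come the remaining suspects, unfolding of free enzyme and the homo dimer. In Wednesday's run target reads 31 % at 5.00 h and 31 % at 8.00 h, with 33 % of starting material still there, so I commit to 31.0 % at 10 h. Target has taken 44.3 % of the second substrate's charge, but [second substrate] was not read. From these readings I do not choose between a loss of free enzyme and a loss of second substrate to homo dimer. Whichever option restarts the cycle should bring about y times the starting material left, 16 percentage points.

The forecast gives 31 % now and names south-east as best, with 41 % after it against 32 % after east, on the ground that “Such a sharp exponential stop fits enzyme unfolding”.

The flask gives 34.3 %, and east is best at 54.9 %, a gain of 21 points, while south-east ends at 34.6 %.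

    free enzyme → unfolded enzyme (k = 6.46 × 10⁻⁴ /min, Ea = 204 kJ/mol)
    starting material + free enzyme ⇌ first complex (K = 219 /M, k = 21400 /M/s, Ea = 23.0 kJ/mol, ΔH = −30.0 kJ/mol)
    first complex → loaded enzyme + first product (k = 3350 /min, Ea = 49.0 kJ/mol)
    second substrate + loaded enzyme ⇌ second complex (K = 6.24 /M, k = 85900 /M/min, Ea = 40.0 kJ/mol, ΔH = 0 kJ/mol)
    second complex → free enzyme + target (k = 656 /min, Ea = 64.0 kJ/mol)
    starting material + first product → side product (k = 4.31 /M/min, Ea = 56.0 kJ/mol)
    2 second substrate → homo dimer (k = 0.229 /M/min, Ea = 48.0 kJ/mol)
    (constants at 5 °C)

In the flask, by 5.00 h the cycle and the dimerisation have together brought second substrate to 4.34 % of its charge, with homo dimer at 0.00882 M. At 10.0 h it stands at 0.489 % while 31.5 % of starting material remains and unfolded enzyme holds 0.0438 % of the catalyst. For east, y times that starting material gives 15 points against the 21 points found. In the neighbour flask with 7.2 × 10⁻⁶ M of free enzyme, starting material stands at 0 %, y gives 47.0 %, and that flask holds 53.7 % of target.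

All runs come from a simulation for substances that don't exist.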